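## Retrosynthetic overview (azulene numbering of the target skeleton: ring A = C1–C3/C3a/C8a, ring B = C3a–C8a)

1. Target ⇐ epoxidation of the ring-A olefin (both epoxide C–O bonds) directed by the free C7 hydroxyl, after global desilylation.
2. Key C–O bond: the C5–O–aroyl ester bond is made in the step that closes ring B, an acyloxy-Sakurai cyclisation of a C5 aldehyde onto a C4 allylsilane with the benzoic anhydride; the isopropenyl group is then hydrogenated.
3. The C5 oxygen comes from hydroboration–oxidation of the linalool vinyl group; the allylsilane comes from Wittig olefination of a ring-A aldehyde.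
4. Ring A (cyclopentene) is made first by McMurry coupling of a 1,5-keto aldehyde, which comes from an amine-catalysed Michael addition that sets C8a and C3a.
5. The C7 carbinol centre is bought with (R)-linalool; ring order A, then B, epoxide last.

Assumption: (R)-(−)-linalool of ≥95% ee and 4-[(tert-butyldimethylsilyl)oxy]benzoic acid are purchased; minor diastereomers from residual (S)-linalool are removed by chromatography after ring B is closed.

## Route

Step 1
Reactants: 1 (R)-(−)-linalool [(3R)-3,7-dimethylocta-1,6-dien-3-ol]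
Product: 2 triethyl{[(3R)-3,7-dimethylocta-1,6-dien-3-yl]oxy}silane
Conditions: Et3SiOTf, 2,6-lutidine, CH2Cl2, −78 → 0 °C
Reagents that add atoms: triethylsilyl trifluoromethanesulfonate, CC[Si](CC)(CC)OS(=O)(=O)C(F)(F)F
Why: Silyl-triflate silylation caps the hindered tertiary allylic alcohol, which low-valent titanium in step 4 would otherwise attack; the future C7 stereocentre is carried unchanged from linalool.

Step 2
Reactants: 2 triethyl{[(3R)-3,7-dimethylocta-1,6-dien-3-yl]oxy}silane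
Product: 4 (4R)-4-methyl-4-[(triethylsilyl)oxy]hex-5-enal, via ozonide 3 (not isolated)
Conditions: O3 (1.0 equiv), CH2Cl2, −78 °C; then Me2S, −78 → 23 °C
Reagents that add atoms: ozone, [O-][O+]=O
Why: Chemoselective ozonolysis, because the electron-rich trisubstituted olefin reacts far faster than the vinyl group next to the silyloxy-bearing quaternary carbon; the stereocentre is not involved.

Step 3
Reactants: 4 (4R)-4-methyl-4-[(triethylsilyl)oxy]hex-5-enal; 5 ethyl (2E)-4-oxopent-2-enoate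
Product: 6 ethyl (2R,3S,5R)-3-formyl-5-methyl-2-(2-oxopropyl)-5-[(triethylsilyl)oxy]hept-6-enoate
Conditions: (R)-2-[diphenyl(trimethylsilyloxy)methyl]pyrrolidine (10 mol %), 4-nitrophenol (20 mol %), CH2Cl2, 0 °C
Reagents that add atoms: none
Why: Hayashi–Jørgensen enamine Michael addition to a γ-oxo enoate: the (E)-enamine attacks the carbon β to the ketone from the face not shielded by the diarylsilyloxymethyl group through Seebach's synclinal transition state, giving the syn (2R,3S) adduct whose two new centres become C3a and C8a with the trans ring fusion.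

Step 4
Reactants: 6 ethyl (2R,3S,5R)-3-formyl-5-methyl-2-(2-oxopropyl)-5-[(triethylsilyl)oxy]hept-6-enoate
Product: 7 ethyl (1R,2R)-4-methyl-2-{(2R)-2-methyl-2-[(triethylsilyl)oxy]but-3-en-1-yl}cyclopent-3-ene-1-carboxylate
Conditions: TiCl3(DME)1.5, Zn–Cu couple, DME, reflux, 6 added over 20 h
Reagents that add atoms: none
Why: McMurry reductive coupling of the 1,5-keto aldehyde closes ring A as the 1-methylcyclopentene with the olefin fixed between the former aldehyde and ketone carbons; the two stereocentres are untouched and end trans.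

Step 5
Reactants: 7 ethyl (1R,2R)-4-methyl-2-{(2R)-2-methyl-2-[(triethylsilyl)oxy]but-3-en-1-yl}cyclopent-3-ene-1-carboxylate
Product: 8 (1R,2R)-4-methyl-2-{(2R)-2-methyl-2-[(triethylsilyl)oxy]but-3-en-1-yl}cyclopent-3-ene-1-carbaldehyde
Conditions: i-Bu2AlH (1.1 equiv), CH2Cl2, −78 °C; aq. potassium sodium tartrate
Reagents that add atoms: none
Why: Partial ester reduction with DIBAL-H at −78 °C stops at the aluminium hemiacetal and gives the aldehyde on work-up; the trans arrangement is also the thermodynamic one, so the α-centre is not at risk.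

Step 6
Reactants: 8 (1R,2R)-4-methyl-2-{(2R)-2-methyl-2-[(triethylsilyl)oxy]but-3-en-1-yl}cyclopent-3-ene-1-carbaldehyde
Product: 9 triethyl[((2R)-2-methyl-1-{(1S,5R)-3-methyl-5-[2-methyl-3-(trimethylsilyl)prop-1-en-1-yl]cyclopent-2-en-1-yl}but-3-en-2-yl)oxy]silane (E/Z mixture)
Conditions: [Ph3PCH(CH3)CH2SiMe3]I, n-BuLi, THF, 0 °C; then 8, −78 → 23 °C
Reagents that add atoms: triphenyl[1-(trimethylsilyl)propan-2-yl]phosphonium iodide, CC(C[Si](C)(C)C)[P+](c1ccccc1)(c1ccccc1)c1ccccc1.[I-]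
Why: Wittig olefination with the β-silyl ylide (Seyferth–Fleming allylsilane synthesis, salt made beforehand from EtPPh3Br, n-BuLi and ICH2SiMe3) gives a 2-methylallylsilane whose C4 terminus is far more nucleophilic than the ring-A olefin, which would otherwise compete in a six-membered cyclisation in step 9; the olefin geometry is lost in step 9 and does not matter.

Step 7
Reactants: 9 triethyl[((2R)-2-methyl-1-{(1S,5R)-3-methyl-5-[2-methyl-3-(trimethylsilyl)prop-1-en-1-yl]cyclopent-2-en-1-yl}but-3-en-2-yl)oxy]silane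
Product: 11 (3R)-3-methyl-4-{(1S,5R)-3-methyl-5-[2-methyl-3-(trimethylsilyl)prop-1-en-1-yl]cyclopent-2-en-1-yl}-3-[(triethylsilyl)oxy]butan-1-ol, via alkylborane 10 (not isolated)
Conditions: 9-BBN, THF, 0 → 23 °C; then NaOH, H2O2, 0 °C
Reagents that add atoms: hydrogen peroxide, OO; 9-borabicyclo[3.3.1]nonane (its atoms stay in 10 only), B1C2CCCC1CCC2
Why: Hydroboration–oxidation: 9-BBN adds only to the monosubstituted vinyl group with boron on the terminal carbon, and alkaline peroxide then forms the C5–O bond with retention, leaving the two trisubstituted olefins untouched.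

Step 8
Reactants: 11 (3R)-3-methyl-4-{(1S,5R)-3-methyl-5-[2-methyl-3-(trimethylsilyl)prop-1-en-1-yl]cyclopent-2-en-1-yl}-3-[(triethylsilyl)oxy]butan-1-ol
Product: 12 (3R)-3-methyl-4-{(1S,5R)-3-methyl-5-[2-methyl-3-(trimethylsilyl)prop-1-en-1-yl]cyclopent-2-en-1-yl}-3-[(triethylsilyl)oxy]butanal
Conditions: Dess–Martin periodinane, CH2Cl2, 0 → 23 °C
Reagents that add atoms: none
Why: Dess–Martin oxidation of the primary alcohol to the aldehyde under mild, Lewis-acid-free conditions that leave the allylsilane and the silyl ether intact.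

Step 9
Reactants: 12 (3R)-3-methyl-4-{(1S,5R)-3-methyl-5-[2-methyl-3-(trimethylsilyl)prop-1-en-1-yl]cyclopent-2-en-1-yl}-3-[(triethylsilyl)oxy]butanal; 13 4-[(tert-butyldimethylsilyl)oxy]benzoic acid
Product: 14 (3aR,4R,5S,7R,8aS)-2,7-dimethyl-4-(prop-1-en-2-yl)-7-[(triethylsilyl)oxy]-3,3a,4,5,6,7,8,8a-octahydroazulen-5-yl 4-[(tert-butyldimethylsilyl)oxy]benzoate
Conditions: 13 (2.2 equiv), DCC (1.1 equiv), CH2Cl2, 23 °C (anhydride formed in the flask); then 12, Sc(OTf)3 (10 mol %), MeCN/CH2Cl2, −40 → 0 °C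
Reagents that add atoms: none
Why: Proposed new method: intramolecular acyloxy-Sakurai cyclisation, in which Sc(OTf)3 turns the aldehyde and the aroyl anhydride into the gem-diacyloxy acetal and ionises it to an O-acyl oxocarbenium ion (the new acyl C–O bond on the C5 oxygen), which the tethered allylsilane attacks at C4 (SE2', loss of Me3Si) through a chair-like synclinal transition state with both new substituents equatorial, closing ring B and setting C4 (isopropenyl cis to C3a–H) and C5 (acyloxy trans to isopropenyl); plain Sakurai addition followed by Sc(OTf)3-catalysed acylation of the silyl ether converges on the same ester; the closest known reaction type is the Sc(OTf)3-catalysed intermolecular Sakurai allylation of aldehydes in the presence of acetic anhydride, which gives homoallylic acetates via acylals but has not been shown intramolecularly, for a seven-membered ring, or with an aroyl anhydride.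

Step 10
Reactants: 14 (3aR,4R,5S,7R,8aS)-2,7-dimethyl-4-(prop-1-en-2-yl)-7-[(triethylsilyl)oxy]-3,3a,4,5,6,7,8,8a-octahydroazulen-5-yl 4-[(tert-butyldimethylsilyl)oxy]benzoate
Product: 15 (3aR,4S,5S,7R,8aS)-2,7-dimethyl-4-(propan-2-yl)-7-[(triethylsilyl)oxy]-3,3a,4,5,6,7,8,8a-octahydroazulen-5-yl 4-[(tert-butyldimethylsilyl)oxy]benzoate
Conditions: H2 (1 atm), RhCl(PPh3)3 (5 mol %), benzene, 23 °C
Reagents that add atoms: none
Why: Homogeneous hydrogenation with RhCl(PPh3)3 reduces the 1,1-disubstituted isopropenyl group much faster than the trisubstituted ring-A olefin; no stereocentre is made or touched (C4 only changes descriptor).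

Step 11
Reactants: 15 (3aR,4S,5S,7R,8aS)-2,7-dimethyl-4-(propan-2-yl)-7-[(triethylsilyl)oxy]-3,3a,4,5,6,7,8,8a-octahydroazulen-5-yl 4-[(tert-butyldimethylsilyl)oxy]benzoate
Product: 16 (3aR,4S,5S,7R,8aS)-7-hydroxy-2,7-dimethyl-4-(propan-2-yl)-3,3a,4,5,6,7,8,8a-octahydroazulen-5-yl 4-hydroxybenzoate
Conditions: HF·pyridine, pyridine, THF, 0 → 23 °C
Reagents that add atoms: none
Why: Fluoride-mediated global desilylation removes the tertiary triethylsilyl ether and the aryl silyl ether while the hindered benzoate and the olefin are stable; it is done before the acid-sensitive epoxide exists.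

Step 12
Reactants: 16 (3aR,4S,5S,7R,8aS)-7-hydroxy-2,7-dimethyl-4-(propan-2-yl)-3,3a,4,5,6,7,8,8a-octahydroazulen-5-yl 4-hydroxybenzoate
Product: 17 (1S,2R,3aR,4S,5S,7R,8aS)-1,2-epoxy-7-hydroxy-2,7-dimethyl-4-(propan-2-yl)decahydroazulen-5-yl 4-hydroxybenzoate
Conditions: VO(acac)2 (5 mol %), t-BuOOH (1.5 equiv, decane), CH2Cl2, 0 → 23 °C
Reagents that add atoms: tert-butyl hydroperoxide, CC(C)(C)OO
Why: Hydroxyl-directed epoxidation (Sharpless–Michaelson VO(acac)2/t-BuOOH): the bishomoallylic tertiary C7–OH sits on the same face of ring A as the C8a–C8 bond, binds the vanadium alkylperoxide and delivers oxygen to that face, setting C1 and C2; opening of the epoxide by the same hydroxyl would need a trans-fused oxabicycle and is not expected.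

## Compound list

1 | (R)-(−)-linalool, (3R)-3,7-dimethylocta-1,6-dien-3-ol | CC(C)=CCC[C@@](C)(O)C=C | starting material
2 | triethyl{[(3R)-3,7-dimethylocta-1,6-dien-3-yl]oxy}silane | CC(C)=CCC[C@@](C)(O[Si](CC)(CC)CC)C=C | intermediate
3 | 3,3-dimethyl-5-{(3R)-3-methyl-3-[(triethylsilyl)oxy]pent-4-en-1-yl}-1,2,4-trioxolane (ozonide, both epimers at the ring CH) | CC1(C)OOC(CC[C@@](C)(O[Si](CC)(CC)CC)C=C)O1 | intermediate
4 | (4R)-4-methyl-4-[(triethylsilyl)oxy]hex-5-enal | O=CCC[C@@](C)(O[Si](CC)(CC)CC)C=C | intermediate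
5 | ethyl (2E)-4-oxopent-2-enoate | CCOC(=O)/C=C/C(C)=O | starting material
6 | ethyl (2R,3S,5R)-3-formyl-5-methyl-2-(2-oxopropyl)-5-[(triethylsilyl)oxy]hept-6-enoate | CCOC(=O)[C@@H]([C@@H](C=O)C[C@@](C)(O[Si](CC)(CC)CC)C=C)CC(C)=O | intermediate
7 | ethyl (1R,2R)-4-methyl-2-{(2R)-2-methyl-2-[(triethylsilyl)oxy]but-3-en-1-yl}cyclopent-3-ene-1-carboxylate | CCOC(=O)[C@@H]1CC(C)=C[C@H]1C[C@@](C)(O[Si](CC)(CC)CC)C=C | intermediate
8 | (1R,2R)-4-methyl-2-{(2R)-2-methyl-2-[(triethylsilyl)oxy]but-3-en-1-yl}cyclopent-3-ene-1-carbaldehyde | O=C[C@@H]1CC(C)=C[C@H]1C[C@@](C)(O[Si](CC)(CC)CC)C=C | intermediate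
9 | triethyl[((2R)-2-methyl-1-{(1S,5R)-3-methyl-5-[2-methyl-3-(trimethylsilyl)prop-1-en-1-yl]cyclopent-2-en-1-yl}but-3-en-2-yl)oxy]silane (E/Z mixture) | C[Si](C)(C)CC(C)=C[C@@H]1CC(C)=C[C@H]1C[C@@](C)(O[Si](CC)(CC)CC)C=C | intermediate
10 | B-alkyl-9-borabicyclo[3.3.1]nonane from 9 (boron on the terminal carbon of the former vinyl group, other centres as in 9) | C[Si](C)(C)CC(C)=C[C@@H]1CC(C)=C[C@H]1C[C@@](C)(O[Si](CC)(CC)CC)CCB2C3CCCC2CCC3 | intermediate
11 | (3R)-3-methyl-4-{(1S,5R)-3-methyl-5-[2-methyl-3-(trimethylsilyl)prop-1-en-1-yl]cyclopent-2-en-1-yl}-3-[(triethylsilyl)oxy]butan-1-ol | C[Si](C)(C)CC(C)=C[C@@H]1CC(C)=C[C@H]1C[C@@](C)(O[Si](CC)(CC)CC)CCO | intermediate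
12 | (3R)-3-methyl-4-{(1S,5R)-3-methyl-5-[2-methyl-3-(trimethylsilyl)prop-1-en-1-yl]cyclopent-2-en-1-yl}-3-[(triethylsilyl)oxy]butanal | C[Si](C)(C)CC(C)=C[C@@H]1CC(C)=C[C@H]1C[C@@](C)(O[Si](CC)(CC)CC)CC=O | intermediate
13 | 4-[(tert-butyldimethylsilyl)oxy]benzoic acid | CC(C)(C)[Si](C)(C)Oc1ccc(cc1)C(O)=O | starting material
14 | (3aR,4R,5S,7R,8aS)-2,7-dimethyl-4-(prop-1-en-2-yl)-7-[(triethylsilyl)oxy]-3,3a,4,5,6,7,8,8a-octahydroazulen-5-yl 4-[(tert-butyldimethylsilyl)oxy]benzoate | CC(=C)[C@H]1[C@@H]2CC(C)=C[C@H]2C[C@@](C)(O[Si](CC)(CC)CC)C[C@@H]1OC(=O)c1ccc(O[Si](C)(C)C(C)(C)C)cc1 | intermediate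
15 | (3aR,4S,5S,7R,8aS)-2,7-dimethyl-4-(propan-2-yl)-7-[(triethylsilyl)oxy]-3,3a,4,5,6,7,8,8a-octahydroazulen-5-yl 4-[(tert-butyldimethylsilyl)oxy]benzoate | CC(C)[C@H]1[C@@H]2CC(C)=C[C@H]2C[C@@](C)(O[Si](CC)(CC)CC)C[C@@H]1OC(=O)c1ccc(O[Si](C)(C)C(C)(C)C)cc1 | intermediate
16 | (3aR,4S,5S,7R,8aS)-7-hydroxy-2,7-dimethyl-4-(propan-2-yl)-3,3a,4,5,6,7,8,8a-octahydroazulen-5-yl 4-hydroxybenzoate | CC(C)[C@H]1[C@@H]2CC(C)=C[C@H]2C[C@@](C)(O)C[C@@H]1OC(=O)c1ccc(O)cc1 | intermediate
17 | (1S,2R,3aR,4S,5S,7R,8aS)-1,2-epoxy-7-hydroxy-2,7-dimethyl-4-(propan-2-yl)decahydroazulen-5-yl 4-hydroxybenzoate | CC(C)[C@H]1[C@@H]2C[C@@]3(C)O[C@H]3[C@H]2C[C@@](C)(O)C[C@@H]1OC(=O)c1ccc(O)cc1 | target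

## Step count and risk

Total steps: 12. Longest linear sequence: 12 steps (1 to 17); 5 and 13 are bought.

Three steps most likely to fail:

The proposed acyloxy-Sakurai cyclisation (step 9) may give unacylated alcohol, β-elimination of the silyloxy group, or the wrong C5 epimer. The fallback is known chemistry: set out from 12, run a standard intramolecular Hosomi–Sakurai reaction (BF3·OEt2, CH2Cl2, −78 °C) to the homoallylic alcohol (3aR,4R,5S,7R,8aS)-2,7-dimethyl-4-(prop-1-en-2-yl)-7-[(triethylsilyl)oxy]-3,3a,4,5,6,7,8,8a-octahydroazulen-5-ol F1, and esterify it with 13 under Steglich conditions (DCC, DMAP, CH2Cl2), which comes back to the route at 14. If the cyclisation gives the C5 epimer instead, a Mitsunobu esterification with 13 inverts it to the same ester.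

The McMurry coupling (step 4) has to tolerate an ester and two epimerisable centres. The fallback sets out from 6 and replaces the one-step deoxygenative coupling by a pinacol/Corey–Winter sequence. SmI2 (THF, t-BuOH, −78 °C) gives the cis-diol ethyl (1R,2S)-3,4-dihydroxy-4-methyl-2-{(2R)-2-methyl-2-[(triethylsilyl)oxy]but-3-en-1-yl}cyclopentane-1-carboxylate F2. 1,1'-Thiocarbonyldiimidazole converts it into the cyclic thionocarbonate ethyl (4S,5R)-6a-methyl-4-{(2R)-2-methyl-2-[(triethylsilyl)oxy]but-3-en-1-yl}-2-sulfanylidenetetrahydro-3aH-cyclopenta[d][1,3]dioxole-5-carboxylate F3. Heating F3 with P(OMe)3 returns to the route at 7.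

The directed epoxidation (step 12) relies on a remote tertiary hydroxyl and runs in the presence of a free phenol that can bind vanadium. The fallback sets out from 15 and changes the order of events so that the phenol stays protected. PPTS in MeOH removes only the tertiary triethylsilyl ether to give (3aR,4S,5S,7R,8aS)-7-hydroxy-2,7-dimethyl-4-(propan-2-yl)-3,3a,4,5,6,7,8,8a-octahydroazulen-5-yl 4-[(tert-butyldimethylsilyl)oxy]benzoate F4. VO(acac)2/t-BuOOH then gives (1S,2R,3aR,4S,5S,7R,8aS)-1,2-epoxy-7-hydroxy-2,7-dimethyl-4-(propan-2-yl)decahydroazulen-5-yl 4-[(tert-butyldimethylsilyl)oxy]benzoate F5. Bu4NF buffered with AcOH removes the aryl silyl ether and comes back to the route at 17.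

## Further compounds

F1 | step 9 | (3aR,4R,5S,7R,8aS)-2,7-dimethyl-4-(prop-1-en-2-yl)-7-[(triethylsilyl)oxy]-3,3a,4,5,6,7,8,8a-octahydroazulen-5-ol | CC(=C)[C@H]1[C@@H]2CC(C)=C[C@H]2C[C@@](C)(O[Si](CC)(CC)CC)C[C@@H]1O
F2 | step 4 | ethyl (1R,2S)-3,4-dihydroxy-4-methyl-2-{(2R)-2-methyl-2-[(triethylsilyl)oxy]but-3-en-1-yl}cyclopentane-1-carboxylate (cis-3,4-diol) | CCOC(=O)[C@@H]1CC(C)(O)C(O)[C@H]1C[C@@](C)(O[Si](CC)(CC)CC)C=C
F3 | step 4 | ethyl (4S,5R)-6a-methyl-4-{(2R)-2-methyl-2-[(triethylsilyl)oxy]but-3-en-1-yl}-2-sulfanylidenetetrahydro-3aH-cyclopenta[d][1,3]dioxole-5-carboxylate (cis-fused) | CCOC(=O)[C@@H]1CC2(C)OC(=S)OC2[C@H]1C[C@@](C)(O[Si](CC)(CC)CC)C=C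
F4 | step 12 | (3aR,4S,5S,7R,8aS)-7-hydroxy-2,7-dimethyl-4-(propan-2-yl)-3,3a,4,5,6,7,8,8a-octahydroazulen-5-yl 4-[(tert-butyldimethylsilyl)oxy]benzoate | CC(C)[C@H]1[C@@H]2CC(C)=C[C@H]2C[C@@](C)(O)C[C@@H]1OC(=O)c1ccc(O[Si](C)(C)C(C)(C)C)cc1
F5 | step 12 | (1S,2R,3aR,4S,5S,7R,8aS)-1,2-epoxy-7-hydroxy-2,7-dimethyl-4-(propan-2-yl)decahydroazulen-5-yl 4-[(tert-butyldimethylsilyl)oxy]benzoate | CC(C)[C@H]1[C@@H]2C[C@@]3(C)O[C@H]3[C@H]2C[C@@](C)(O)C[C@@H]1OC(=O)c1ccc(O[Si](C)(C)C(C)(C)C)cc1
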